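**Plan**

1. Cuts: the oxolane O1–C5 and C2–C3 bonds (an anti-aldol pair: inner-unit aldehyde plus a C4-benzyl butanoyl imide); in each dihydrobenzofuran the C3–C3a bond (read backwards as a one-carbon ring expansion to a 3-diazoflavanone); each flavanone C2–aryl bond (chromone plus arylboronic acid).
2. Forward: 6-bromo-8-methoxychromone → outer flavanone → outer dihydrobenzofuran (ring contraction) → its boronic acid → inner flavanone → inner dihydrobenzofuran (ring contraction) → aldehyde → aldol chain → oxolane closed last → desilylation.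
3. Enabling feature: the inner dihydrobenzofuran carries at C3 an exocyclic CH2OH carbon next to the fused aryl carbon C3a, so it is a chroman-4-one short of one ring atom; flavanone C4 becomes that exocyclic carbon when C4a moves from C4 to C3.
4. Stereochemistry: C2 of each dihydrobenzofuran comes from ligand-controlled conjugate addition (enantiomeric ligands) and C3 from equilibration to the trans ester. Oxolane C4 comes from auxiliary-controlled alkylation, C3 and C2 from an auxiliary-controlled anti-aldol, and the all-cis ring is kept because closure is an SN2 displacement at the primary carbon C5.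

Key step: step 13

Remark on the target: the oxolane is read from the SMILES as (2R,3R,4R) with aryl, hydroxymethyl and benzyl groups all cis (the C2 epimer of the lariciresinol pattern); both dihydrobenzofurans are trans.
Remark on step 5 and step 11: the (S)-pyridine-oxazoline ligand is assumed to give the (2R)-flavanone, by analogy with its sense for cyclic enones; if the sense is opposite, the two ligand enantiomers are exchanged between these steps.
Remark on step 23: the MgCl2-catalysed anti-aldol is assumed to take the aldehyde onto the face of the chelated (Z)-enolate opposite the C4 benzyl group of the auxiliary (the sense of enolate alkylation), which calls for the (4R)-auxiliary; if the sense is opposite, the (4S)-auxiliary is attached in step 22 with no other change.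
Notation: TIPS = triisopropylsilyl, TBS = tert-butyldimethylsilyl, TBDPS = tert-butyldiphenylsilyl, Piv = pivaloyl. Ar1 = 3-methoxy-4-(TIPS-oxy)phenyl. DB1 = (2S,3R)-3-(TBS-oxymethyl)-7-methoxy-2-Ar1-2,3-dihydro-1-benzofuran-5-yl (trans). DB2 = (2R,3S)-3-(TBS-oxymethyl)-7-methoxy-2-DB1-2,3-dihydro-1-benzofuran-5-yl (trans). Oxolane locants: O1, C2 (aryl), C3 (CH2O), C4 (benzyl), C5.

**Route**

Step 1
Reactants: 1 1-(2-hydroxy-3-methoxyphenyl)ethanone
Product: 2 1-(5-bromo-2-hydroxy-3-methoxyphenyl)ethanone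
Conditions: NBS, MeCN, 0 °C → rt
Reagents that add atoms: N-bromosuccinimide, O=C1CCC(=O)N1Br
Why: Electrophilic aromatic bromination goes para to the phenol hydroxyl because both ortho positions are substituted, so a single regioisomer is expected.

Step 2
Reactants: 2 1-(5-bromo-2-hydroxy-3-methoxyphenyl)ethanone; 3 N,N-dimethylformamide dimethyl acetal
Product: 5 6-bromo-8-methoxy-4H-chromen-4-one, via enaminone 4 (not isolated)
Conditions: 3, toluene, 100 °C; then conc. HCl, CH2Cl2, 40 °C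
Reagents that add atoms: none
Why: Condensation of the acetyl methyl group with the amide acetal gives the enaminone, and acid then triggers 6-endo oxa-Michael addition of the phenol with loss of dimethylamine, the standard enaminone route to chromones.

Step 3
Reactants: 6 4-bromo-2-methoxyphenol
Product: 7 (4-bromo-2-methoxyphenoxy)triisopropylsilane
Conditions: TIPSCl, imidazole, DMF, rt
Reagents that add atoms: triisopropylsilyl chloride, CC(C)[Si](Cl)(C(C)C)C(C)C
Why: Imidazole-promoted silylation of the phenol, chosen so that every protecting group of the route falls to fluoride in the last step.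

Step 4
Reactants: 7 (4-bromo-2-methoxyphenoxy)triisopropylsilane
Product: 10 Ar1–boronic acid, via aryllithium 8 (not isolated), via lithium triisopropoxyborate 9 (not isolated)
Conditions: n-BuLi, THF, −78 °C; B(OiPr)3, −78 °C → rt; 1 M aq. HCl
Reagents that add atoms: triisopropyl borate, CC(C)OB(OC(C)C)OC(C)C; water, O; n-butyllithium, [Li]CCCC (lithium stays only in 8 and 9)
Why: Bromine–lithium exchange, borylation with the trialkyl borate and hydrolysis is the standard route to arylboronic acids, and the aryl silyl ether is inert at −78 °C.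

Step 5
Reactants: 5 6-bromo-8-methoxy-4H-chromen-4-one; 10 Ar1–boronic acid
Product: 11 (2S)-6-bromo-8-methoxy-2-Ar1-chroman-4-one
Conditions: Pd(OCOCF3)2 (5 mol%), (R)-4-tert-butyl-2-(pyridin-2-yl)-4,5-dihydro-1,3-oxazole (6 mol%), NH4PF6 (30 mol%), H2O (5 equiv), ClCH2CH2Cl, 60 °C
Reagents that add atoms: none
Why: Asymmetric conjugate addition of the arylboronic acid to the chromone under divalent-palladium/pyridine-oxazoline catalysis (transmetalation, face-selective carbopalladation, protonolysis of the palladium enolate) sets C2 under ligand control, and the aryl bromide survives because no zerovalent palladium is formed.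

Step 6
Reactants: 11 (2S)-6-bromo-8-methoxy-2-Ar1-chroman-4-one
Product: 14 (2R)-6-bromo-3-diazo-8-methoxy-2-Ar1-chroman-4-one, via lithium enolate 12 (not isolated), via trifluoroacetyl enol 13 (not isolated)
Conditions: LiN(SiMe3)2, THF, −78 °C, 5 min; CF3CO2CH2CF3, −78 °C; aq. HCl; then 4-acetamidobenzenesulfonyl azide, Et3N, H2O (1 equiv), MeCN, 0 °C → rt
Reagents that add atoms: 4-acetamidobenzenesulfonyl azide, CC(=O)Nc1ccc(cc1)S(=O)(=O)N=[N+]=[N-]; lithium bis(trimethylsilyl)amide, [Li]N([Si](C)(C)C)[Si](C)(C)C (lithium stays only in 12); 2,2,2-trifluoroethyl trifluoroacetate, O=C(OCC(F)(F)F)C(F)(F)F (its CF3CO group stays only in 13)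
Why: Kinetic enolisation and immediate C-trifluoroacetylation at −78 °C should outrun retro-oxa-Michael opening of the enolate, after which Regitz-type diazo transfer to the activated 1,3-dicarbonyl with loss of the trifluoroacetyl group installs the diazo group without touching C2 (the descriptor changes only because the diazo carbon outranks the aryl group).

Step 7
Reactants: 14 (2R)-6-bromo-3-diazo-8-methoxy-2-Ar1-chroman-4-one
Product: 17 methyl (2S,3S)-5-bromo-7-methoxy-2-Ar1-2,3-dihydro-1-benzofuran-3-carboxylate, via ketene 15 (not isolated), via cis ester 16 (not isolated)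
Conditions: hν (365 nm), MeOH–THF 1:1, 10 °C, degassed; then DBU (0.2 equiv), 23 °C
Reagents that add atoms: methanol, CO
Why: Photochemical Wolff rearrangement with ring contraction (C4a shifts from C4 to C3 and methanol traps the ketene), as analysed for step 13, carries C2 over unchanged and sets C3 trans by base equilibration of the ester.

Step 8
Reactants: 17 methyl (2S,3S)-5-bromo-7-methoxy-2-Ar1-2,3-dihydro-1-benzofuran-3-carboxylate
Product: 18 [(2S,3R)-5-bromo-7-methoxy-2-Ar1-2,3-dihydro-1-benzofuran-3-yl]methanol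
Conditions: LiBH4, THF–MeOH, 0 °C → rt
Reagents that add atoms: none
Why: Hydride reduction of the ester to the primary alcohol with LiBH4 leaves the aryl bromide and the aryl silyl ether untouched and ends the epimerisability of C3.

Step 9
Reactants: 18 [(2S,3R)-5-bromo-7-methoxy-2-Ar1-2,3-dihydro-1-benzofuran-3-yl]methanol
Product: 19 DB1–Br
Conditions: TBSCl, imidazole, DMF, rt
Reagents that add atoms: tert-butyldimethylsilyl chloride, CC(C)(C)[Si](C)(C)Cl
Why: Standard silylation of the primary alcohol, so that the later organolithium and enolate steps meet no acidic hydrogen.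

Step 10
Reactants: 19 DB1–Br
Product: 22 DB1–boronic acid, via aryllithium 20 (not isolated), via lithium triisopropoxyborate 21 (not isolated)
Conditions: n-BuLi, THF, −78 °C; B(OiPr)3, −78 °C → rt; aq. AcOH
Reagents that add atoms: triisopropyl borate, CC(C)OB(OC(C)C)OC(C)C; water, O; n-butyllithium, [Li]CCCC (lithium stays only in 20 and 21)
Why: Bromine–lithium exchange at −78 °C, borylation and mild hydrolysis as in step 4, with both silyl ethers stable to the organolithium at low temperature.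

Step 11
Reactants: 22 DB1–boronic acid; 5 6-bromo-8-methoxy-4H-chromen-4-one
Product: 23 (2R)-6-bromo-8-methoxy-2-DB1-chroman-4-one
Conditions: 5 (1.5 equiv), Pd(OCOCF3)2 (5 mol%), (S)-4-tert-butyl-2-(pyridin-2-yl)-4,5-dihydro-1,3-oxazole (6 mol%), NH4PF6 (30 mol%), H2O (5 equiv), ClCH2CH2Cl, 60 °C
Reagents that add atoms: none
Why: The same palladium-catalysed asymmetric conjugate addition as in step 5, now with the enantiomeric ligand, so that the catalyst and not the remote stereocentres of the boronic acid sets C2 of the second flavanone as R.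

Step 12
Reactants: 23 (2R)-6-bromo-8-methoxy-2-DB1-chroman-4-one
Product: 26 (2S)-6-bromo-3-diazo-8-methoxy-2-DB1-chroman-4-one, via lithium enolate 24 (not isolated), via trifluoroacetyl enol 25 (not isolated)
Conditions: LiN(SiMe3)2, THF, −78 °C, 5 min; CF3CO2CH2CF3, −78 °C; aq. HCl; then 4-acetamidobenzenesulfonyl azide, Et3N, H2O (1 equiv), MeCN, 0 °C → rt
Reagents that add atoms: 4-acetamidobenzenesulfonyl azide, CC(=O)Nc1ccc(cc1)S(=O)(=O)N=[N+]=[N-]; lithium bis(trimethylsilyl)amide, [Li]N([Si](C)(C)C)[Si](C)(C)C (lithium stays only in 24); 2,2,2-trifluoroethyl trifluoroacetate, O=C(OCC(F)(F)F)C(F)(F)F (its CF3CO group stays only in 25)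
Why: Detrifluoroacetylative diazo transfer as in step 6, in which the low-temperature enolate is acylated before it can open to the chalcone phenoxide, so that C2 keeps its spatial arrangement (the descriptor alone changes).

Step 13
Reactants: 26 (2S)-6-bromo-3-diazo-8-methoxy-2-DB1-chroman-4-one
Product: 29 methyl (2R,3R)-5-bromo-7-methoxy-2-DB1-2,3-dihydro-1-benzofuran-3-carboxylate, via ketene 27 (not isolated), via cis ester 28 (not isolated)
Conditions: hν (365 nm), MeOH–THF 1:1, 10 °C, degassed; then DBU (0.2 equiv), 23 °C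
Reagents that add atoms: methanol, CO
Why: Excitation of the s-cis-locked diazo ketone expels N2 with 1,2-shift of the fused aryl carbon C4a from the carbonyl carbon C4 to C3, giving the ring-contracted ketene 27, which methanol captures as the ester; this is a photochemical Wolff rearrangement whose closest analogues are 3-diazochroman-4-ones giving 2,3-dihydrobenzofuran-3-carboxylates and 2-diazo-1-indanones giving benzocyclobutene carboxylates. The five-membered ring is closed not by a cyclisation but by this 1,2-aryl shift, which makes the new C3–C3a bond, turns the pyranone into the dihydrofuran and leaves C4 as the exocyclic ester carbon. C2 is carried over unchanged from flavanone 23 because it takes no part in the rearrangement, while the new centre C3, which kinetic protonation of the ester enol may deliver partly as cis ester 28, is equilibrated by DBU through the ester enolate to the more stable trans arrangement. The step needs migration of the aryl carbon in preference to 1,2-hydride shift from C2 (flavone) or O–H insertion into methanol, and the fixed s-cis geometry of the cyclic diazo ketone, which favours concerted rearrangement from the excited state, should secure this, while irradiation at 365 nm spares the aryl bromide and the silyl ethers. Opening of the ester enolate by β-elimination of the phenoxide would be the reverse of a 5-endo-trig closure and is expected to be slow, so C2 should not be lost during the equilibration.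

Step 14
Reactants: 29 methyl (2R,3R)-5-bromo-7-methoxy-2-DB1-2,3-dihydro-1-benzofuran-3-carboxylate
Product: 30 [(2R,3S)-5-bromo-7-methoxy-2-DB1-2,3-dihydro-1-benzofuran-3-yl]methanol
Conditions: LiBH4, THF–MeOH, 0 °C → rt
Reagents that add atoms: none
Why: LiBH4 reduction of the methyl ester to the hydroxymethyl group, which also removes any later risk of epimerisation at C3.

Step 15
Reactants: 30 [(2R,3S)-5-bromo-7-methoxy-2-DB1-2,3-dihydro-1-benzofuran-3-yl]methanol
Product: 31 DB2–Br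
Conditions: TBSCl, imidazole, DMF, rt
Reagents that add atoms: tert-butyldimethylsilyl chloride, CC(C)(C)[Si](C)(C)Cl
Why: Standard silylation of the primary alcohol ahead of the organolithium step.

Step 16
Reactants: 31 DB2–Br
Product: 33 DB2–carbaldehyde, via aryllithium 32 (not isolated)
Conditions: n-BuLi, THF, −78 °C; DMF, −78 → 0 °C; aq. AcOH
Reagents that add atoms: N,N-dimethylformamide, CN(C)C=O; n-butyllithium, [Li]CCCC (lithium stays only in 32)
Why: Bromine–lithium exchange followed by formylation of the aryllithium with DMF is a standard aldehyde synthesis compatible with silyl ethers at −78 °C.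

Step 17
Reactants: 34 3-(4-hydroxy-3-methoxyphenyl)propanoic acid
Product: 36 3-Ar1-propanoic acid, via silyl ester 35 (not isolated)
Conditions: TIPSCl (2.2 equiv), imidazole, DMF, rt; then 1 M aq. HCl, THF, rt
Reagents that add atoms: triisopropylsilyl chloride, CC(C)[Si](Cl)(C(C)C)C(C)C
Why: Exhaustive silylation followed by selective hydrolysis of the labile silyl ester leaves the phenol protected and the acid free.

Step 18
Reactants: 36 3-Ar1-propanoic acid; 37 (4S)-4-benzyl-1,3-oxazolidin-2-one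
Product: 39 (4S)-4-benzyl-3-(3-Ar1-propanoyl)-1,3-oxazolidin-2-one, via mixed anhydride 38 (not isolated)
Conditions: PivCl, Et3N, THF, −20 °C; then 37, LiCl, rt
Reagents that add atoms: pivaloyl chloride, CC(C)(C)C(Cl)=O (its acyl group stays only in 38)
Why: N-Acylation of the oxazolidinone through the mixed pivalic anhydride under LiCl/Et3N activation is a standard mild imide synthesis.

Step 19
Reactants: 39 (4S)-4-benzyl-3-(3-Ar1-propanoyl)-1,3-oxazolidin-2-one; 40 tert-butyl bromoacetate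
Product: 42 tert-butyl (3R)-3-(Ar1-methyl)-4-[(4S)-4-benzyl-2-oxo-1,3-oxazolidin-3-yl]-4-oxobutanoate, via sodium enolate 41 (not isolated)
Conditions: NaN(SiMe3)2, THF, −78 °C; then 40, −78 → −40 °C
Reagents that add atoms: sodium bis(trimethylsilyl)amide, [Na]N([Si](C)(C)C)[Si](C)(C)C (sodium stays only in 41)
Why: Auxiliary-controlled enolate alkylation, in which the chelated (Z)-sodium enolate is attacked by the bromoacetate on the face opposite the C4 benzyl group, sets the future oxolane C4 as R.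

Step 20
Reactants: 42 tert-butyl (3R)-3-(Ar1-methyl)-4-[(4S)-4-benzyl-2-oxo-1,3-oxazolidin-3-yl]-4-oxobutanoate
Product: 43 tert-butyl (3R)-3-(Ar1-methyl)-4-hydroxybutanoate
Conditions: LiBH4, MeOH (1.1 equiv), THF, 0 °C
Reagents that add atoms: none
Why: LiBH4 cleaves the imide reductively to the primary alcohol much faster than it attacks the tert-butyl ester, releasing the auxiliary without touching the stereocentre.

Step 21
Reactants: 43 tert-butyl (3R)-3-(Ar1-methyl)-4-hydroxybutanoate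
Product: 44 tert-butyl (3R)-3-(Ar1-methyl)-4-(pivaloyloxy)butanoate
Conditions: PivCl, pyridine, DMAP (cat.), CH2Cl2, 0 °C → rt
Reagents that add atoms: pivaloyl chloride, CC(C)(C)C(Cl)=O
Why: Acylation of the primary alcohol as a pivalate, an ester that survives the later enolisation and borohydride steps and masks the future ring carbon C5.

Step 22
Reactants: 44 tert-butyl (3R)-3-(Ar1-methyl)-4-(pivaloyloxy)butanoate; 45 (4R)-4-benzyl-1,3-oxazolidin-2-one
Product: 48 (2R)-2-(Ar1-methyl)-4-[(4R)-4-benzyl-2-oxo-1,3-oxazolidin-3-yl]-4-oxobutyl pivalate, via acid 46 (not isolated), via mixed anhydride 47 (not isolated)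
Conditions: CF3CO2H, CH2Cl2, 0 °C → rt; evaporate; then PivCl, Et3N, THF, −20 °C; 45, LiCl, rt
Reagents that add atoms: pivaloyl chloride, CC(C)(C)C(Cl)=O (its acyl group stays only in 47)
Why: Acidolysis of the tert-butyl ester followed by mixed-anhydride N-acylation places the (4R)-auxiliary on the carboxyl group whose α-carbon must become C3.

Step 23
Reactants: 33 DB2–carbaldehyde; 48 (2R)-2-(Ar1-methyl)-4-[(4R)-4-benzyl-2-oxo-1,3-oxazolidin-3-yl]-4-oxobutyl pivalate
Product: 50 (2R,3S,4R)-2-(Ar1-methyl)-3-{[(4R)-4-benzyl-2-oxo-1,3-oxazolidin-3-yl]carbonyl}-4-DB2-4-hydroxybutyl pivalate, via trimethylsilyl ether 49 (not isolated)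
Conditions: 48 (1.5 equiv), MgCl2 (20 mol%), NaSbF6 (30 mol%), Et3N, Me3SiCl, EtOAc, 23 °C; then aq. citric acid, MeOH–THF, 0 °C
Reagents that add atoms: chlorotrimethylsilane, C[Si](C)(C)Cl (its silyl group stays only in 49)
Why: Magnesium-halide-catalysed direct anti-aldol addition of the N-acyloxazolidinone, in which soft enolisation gives the chelated (Z)-enolate, the auxiliary directs the aldehyde to one enolate face (fixing the α-centre, future C3, as S) and the anti topicity fixes the carbinol centre (future C2) as R, with silylation of the aldolate driving turnover.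

Step 24
Reactants: 50 (2R,3S,4R)-2-(Ar1-methyl)-3-{[(4R)-4-benzyl-2-oxo-1,3-oxazolidin-3-yl]carbonyl}-4-DB2-4-hydroxybutyl pivalate
Product: 51 (2R,3R,4R)-2-(Ar1-methyl)-4-DB2-4-hydroxy-3-(hydroxymethyl)butyl pivalate
Conditions: LiBH4, MeOH (1.1 equiv), THF, 0 °C
Reagents that add atoms: none
Why: Reductive removal of the auxiliary with LiBH4 gives the primary alcohol while the pivalate and the silyl ethers survive, and the former α-centre can no longer epimerise.

Step 25
Reactants: 51 (2R,3R,4R)-2-(Ar1-methyl)-4-DB2-4-hydroxy-3-(hydroxymethyl)butyl pivalate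
Product: 52 (2R,3R,4R)-2-(Ar1-methyl)-3-(TBDPS-oxymethyl)-4-DB2-4-hydroxybutyl pivalate
Conditions: TBDPSCl, imidazole, CH2Cl2, 0 °C → rt
Reagents that add atoms: tert-butyldiphenylsilyl chloride, CC(C)(C)[Si](Cl)(c1ccccc1)c1ccccc1
Why: Selective silylation of the primary hydroxyl over the hindered secondary benzylic one with a bulky silyl chloride that resists 1,3-migration.

Step 26
Reactants: 52 (2R,3R,4R)-2-(Ar1-methyl)-3-(TBDPS-oxymethyl)-4-DB2-4-hydroxybutyl pivalate
Product: 53 (1R,2R,3R)-3-(Ar1-methyl)-2-(TBDPS-oxymethyl)-1-DB2-butane-1,4-diol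
Conditions: i-Bu2AlH (4 equiv), CH2Cl2, −78 °C; aq. potassium sodium tartrate
Reagents that add atoms: none
Why: Reductive cleavage of the pivalate with i-Bu2AlH at low temperature frees the C5 hydroxyl without affecting the silyl ethers.

Step 27
Reactants: 53 (1R,2R,3R)-3-(Ar1-methyl)-2-(TBDPS-oxymethyl)-1-DB2-butane-1,4-diol
Product: 55 (2R,3R,4R)-4-(Ar1-methyl)-3-(TBDPS-oxymethyl)-2-DB2-oxolane, via primary tosylate 54 (not isolated)
Conditions: TsCl (1.1 equiv), pyridine, DMAP (cat.), CH2Cl2, 0 °C; then 45 °C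
Reagents that add atoms: 4-toluenesulfonyl chloride, Cc1ccc(cc1)S(Cl)(=O)=O (its sulfonyl group stays only in 54)
Why: Selective sulfonylation of the primary hydroxyl followed by 5-exo-tet intramolecular Williamson etherification, in which substitution occurs at the primary carbon C5, so that the benzylic centre C2 keeps its configuration and the all-cis ring follows from the three centres already set.

Step 28
Reactants: 55 (2R,3R,4R)-4-(Ar1-methyl)-3-(TBDPS-oxymethyl)-2-DB2-oxolane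
Product: 56 CNP0395728.1
Conditions: Bu4NF, AcOH, THF, 0 °C → rt
Reagents that add atoms: none
Why: Fluoride cleaves all five silicon–oxygen bonds, and buffering with acetic acid keeps the liberated phenoxides from forming quinone methides at the benzylic ether positions.

**Compound list**

1 | 1-(2-hydroxy-3-methoxyphenyl)ethanone | CC(=O)c1cccc(OC)c1O | starting material
2 | 1-(5-bromo-2-hydroxy-3-methoxyphenyl)ethanone | CC(=O)c1cc(Br)cc(OC)c1O | intermediate
3 | N,N-dimethylformamide dimethyl acetal | COC(OC)N(C)C | starting material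
4 | (E)-1-(5-bromo-2-hydroxy-3-methoxyphenyl)-3-(dimethylamino)prop-2-en-1-one | CN(C)/C=C/C(=O)c1cc(Br)cc(OC)c1O | intermediate (not isolated)
5 | 6-bromo-8-methoxy-4H-chromen-4-one | O=c1ccoc2c(OC)cc(Br)cc12 | intermediate
6 | 4-bromo-2-methoxyphenol | COc1cc(Br)ccc1O | starting material
7 | (4-bromo-2-methoxyphenoxy)triisopropylsilane | COc1cc(Br)ccc1O[Si](C(C)C)(C(C)C)C(C)C | intermediate
8 | [3-methoxy-4-(triisopropylsilyloxy)phenyl]lithium | COc1cc([Li])ccc1O[Si](C(C)C)(C(C)C)C(C)C | intermediate (not isolated)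
9 | lithium triisopropoxy[3-methoxy-4-(triisopropylsilyloxy)phenyl]borate | [Li+].COc1cc([B-](OC(C)C)(OC(C)C)OC(C)C)ccc1O[Si](C(C)C)(C(C)C)C(C)C | intermediate (not isolated)
10 | [3-methoxy-4-(triisopropylsilyloxy)phenyl]boronic acid | COc1cc(B(O)O)ccc1O[Si](C(C)C)(C(C)C)C(C)C | intermediate
11 | (2S)-6-bromo-8-methoxy-2-Ar1-chroman-4-one | Brc1cc(OC)c2c(c1)C(=O)C[C@@H](c1ccc(O[Si](C(C)C)(C(C)C)C(C)C)c(OC)c1)O2 | intermediate
12 | lithium enolate of 11 (lithium 2H-chromen-4-olate, C2 as in 11) | Brc1cc(OC)c2c(c1)C(O[Li])=C[C@@H](c1ccc(O[Si](C(C)C)(C(C)C)C(C)C)c(OC)c1)O2 | intermediate (not isolated)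
13 | 3-trifluoroacetyl derivative of 11, drawn as the 4-hydroxy-2H-chromene enol (C2 as in 11) | Brc1cc(OC)c2c(c1)C(O)=C(C(=O)C(F)(F)F)[C@@H](c1ccc(O[Si](C(C)C)(C(C)C)C(C)C)c(OC)c1)O2 | intermediate (not isolated)
14 | (2R)-6-bromo-3-diazo-8-methoxy-2-Ar1-chroman-4-one (C2 spatially as in 11) | Brc1cc(OC)c2c(c1)C(=O)C(=[N+]=[N-])[C@@H](c1ccc(O[Si](C(C)C)(C(C)C)C(C)C)c(OC)c1)O2 | intermediate
15 | [5-bromo-7-methoxy-2-Ar1-1-benzofuran-3(2H)-ylidene]methanone (ketene, C2 as in 14) | Brc1cc(OC)c2c(c1)C(=C=O)[C@@H](c1ccc(O[Si](C(C)C)(C(C)C)C(C)C)c(OC)c1)O2 | intermediate (not isolated)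
16 | methyl (2S,3R)-5-bromo-7-methoxy-2-Ar1-2,3-dihydro-1-benzofuran-3-carboxylate (cis) | Brc1cc(OC)c2c(c1)[C@@H](C(=O)OC)[C@@H](c1ccc(O[Si](C(C)C)(C(C)C)C(C)C)c(OC)c1)O2 | intermediate (not isolated)
17 | methyl (2S,3S)-5-bromo-7-methoxy-2-Ar1-2,3-dihydro-1-benzofuran-3-carboxylate (trans) | Brc1cc(OC)c2c(c1)[C@H](C(=O)OC)[C@@H](c1ccc(O[Si](C(C)C)(C(C)C)C(C)C)c(OC)c1)O2 | intermediate
18 | [(2S,3R)-5-bromo-7-methoxy-2-Ar1-2,3-dihydro-1-benzofuran-3-yl]methanol | Brc1cc(OC)c2c(c1)[C@H](CO)[C@@H](c1ccc(O[Si](C(C)C)(C(C)C)C(C)C)c(OC)c1)O2 | intermediate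
19 | DB1–Br: {[(2S,3R)-5-bromo-7-methoxy-2-Ar1-2,3-dihydro-1-benzofuran-3-yl]methoxy}(tert-butyl)dimethylsilane | Brc1cc(OC)c2c(c1)[C@H](CO[Si](C)(C)C(C)(C)C)[C@@H](c1ccc(O[Si](C(C)C)(C(C)C)C(C)C)c(OC)c1)O2 | intermediate
20 | DB1–Li (aryllithium from 19) | [Li]c1cc(OC)c2c(c1)[C@H](CO[Si](C)(C)C(C)(C)C)[C@@H](c1ccc(O[Si](C(C)C)(C(C)C)C(C)C)c(OC)c1)O2 | intermediate (not isolated)
21 | lithium triisopropoxy(DB1)borate | [Li+].CC(C)O[B-](OC(C)C)(OC(C)C)c1cc(OC)c2c(c1)[C@H](CO[Si](C)(C)C(C)(C)C)[C@@H](c1ccc(O[Si](C(C)C)(C(C)C)C(C)C)c(OC)c1)O2 | intermediate (not isolated)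
22 | DB1–boronic acid | OB(O)c1cc(OC)c2c(c1)[C@H](CO[Si](C)(C)C(C)(C)C)[C@@H](c1ccc(O[Si](C(C)C)(C(C)C)C(C)C)c(OC)c1)O2 | intermediate
23 | (2R)-6-bromo-8-methoxy-2-DB1-chroman-4-one | Brc1cc(OC)c2c(c1)C(=O)C[C@H](c1cc(OC)c3c(c1)[C@H](CO[Si](C)(C)C(C)(C)C)[C@@H](c1ccc(O[Si](C(C)C)(C(C)C)C(C)C)c(OC)c1)O3)O2 | intermediate
24 | lithium enolate of 23 (C2 as in 23) | Brc1cc(OC)c2c(c1)C(O[Li])=C[C@H](c1cc(OC)c3c(c1)[C@H](CO[Si](C)(C)C(C)(C)C)[C@@H](c1ccc(O[Si](C(C)C)(C(C)C)C(C)C)c(OC)c1)O3)O2 | intermediate (not isolated)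
25 | 3-trifluoroacetyl derivative of 23, drawn as the 4-hydroxy-2H-chromene enol (C2 as in 23) | Brc1cc(OC)c2c(c1)C(O)=C(C(=O)C(F)(F)F)[C@H](c1cc(OC)c3c(c1)[C@H](CO[Si](C)(C)C(C)(C)C)[C@@H](c1ccc(O[Si](C(C)C)(C(C)C)C(C)C)c(OC)c1)O3)O2 | intermediate (not isolated)
26 | (2S)-6-bromo-3-diazo-8-methoxy-2-DB1-chroman-4-one (C2 spatially as in 23) | Brc1cc(OC)c2c(c1)C(=O)C(=[N+]=[N-])[C@H](c1cc(OC)c3c(c1)[C@H](CO[Si](C)(C)C(C)(C)C)[C@@H](c1ccc(O[Si](C(C)C)(C(C)C)C(C)C)c(OC)c1)O3)O2 | intermediate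
27 | [5-bromo-7-methoxy-2-DB1-1-benzofuran-3(2H)-ylidene]methanone (ketene, C2 as in 26) | Brc1cc(OC)c2c(c1)C(=C=O)[C@H](c1cc(OC)c3c(c1)[C@H](CO[Si](C)(C)C(C)(C)C)[C@@H](c1ccc(O[Si](C(C)C)(C(C)C)C(C)C)c(OC)c1)O3)O2 | intermediate (not isolated)
28 | methyl (2R,3S)-5-bromo-7-methoxy-2-DB1-2,3-dihydro-1-benzofuran-3-carboxylate (cis) | Brc1cc(OC)c2c(c1)[C@H](C(=O)OC)[C@H](c1cc(OC)c3c(c1)[C@H](CO[Si](C)(C)C(C)(C)C)[C@@H](c1ccc(O[Si](C(C)C)(C(C)C)C(C)C)c(OC)c1)O3)O2 | intermediate (not isolated)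
29 | methyl (2R,3R)-5-bromo-7-methoxy-2-DB1-2,3-dihydro-1-benzofuran-3-carboxylate (trans) | Brc1cc(OC)c2c(c1)[C@@H](C(=O)OC)[C@H](c1cc(OC)c3c(c1)[C@H](CO[Si](C)(C)C(C)(C)C)[C@@H](c1ccc(O[Si](C(C)C)(C(C)C)C(C)C)c(OC)c1)O3)O2 | intermediate
30 | [(2R,3S)-5-bromo-7-methoxy-2-DB1-2,3-dihydro-1-benzofuran-3-yl]methanol | Brc1cc(OC)c2c(c1)[C@@H](CO)[C@H](c1cc(OC)c3c(c1)[C@H](CO[Si](C)(C)C(C)(C)C)[C@@H](c1ccc(O[Si](C(C)C)(C(C)C)C(C)C)c(OC)c1)O3)O2 | intermediate
31 | DB2–Br: TBS ether of 30 | Brc1cc(OC)c2c(c1)[C@@H](CO[Si](C)(C)C(C)(C)C)[C@H](c1cc(OC)c3c(c1)[C@H](CO[Si](C)(C)C(C)(C)C)[C@@H](c1ccc(O[Si](C(C)C)(C(C)C)C(C)C)c(OC)c1)O3)O2 | intermediate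
32 | DB2–Li (aryllithium from 31) | [Li]c1cc(OC)c2c(c1)[C@@H](CO[Si](C)(C)C(C)(C)C)[C@H](c1cc(OC)c3c(c1)[C@H](CO[Si](C)(C)C(C)(C)C)[C@@H](c1ccc(O[Si](C(C)C)(C(C)C)C(C)C)c(OC)c1)O3)O2 | intermediate (not isolated)
33 | DB2–carbaldehyde | O=Cc1cc(OC)c2c(c1)[C@@H](CO[Si](C)(C)C(C)(C)C)[C@H](c1cc(OC)c3c(c1)[C@H](CO[Si](C)(C)C(C)(C)C)[C@@H](c1ccc(O[Si](C(C)C)(C(C)C)C(C)C)c(OC)c1)O3)O2 | intermediate
34 | 3-(4-hydroxy-3-methoxyphenyl)propanoic acid | COc1cc(CCC(=O)O)ccc1O | starting material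
35 | triisopropylsilyl 3-Ar1-propanoate | COc1cc(CCC(=O)O[Si](C(C)C)(C(C)C)C(C)C)ccc1O[Si](C(C)C)(C(C)C)C(C)C | intermediate (not isolated)
36 | 3-Ar1-propanoic acid | COc1cc(CCC(=O)O)ccc1O[Si](C(C)C)(C(C)C)C(C)C | intermediate
37 | (4S)-4-benzyl-1,3-oxazolidin-2-one | O=C1OC[C@H](Cc2ccccc2)N1 | starting material
38 | 3-Ar1-propanoic pivalic anhydride | COc1cc(CCC(=O)OC(=O)C(C)(C)C)ccc1O[Si](C(C)C)(C(C)C)C(C)C | intermediate (not isolated)
39 | (4S)-4-benzyl-3-(3-Ar1-propanoyl)-1,3-oxazolidin-2-one | COc1cc(CCC(=O)N2C(=O)OC[C@@H]2Cc2ccccc2)ccc1O[Si](C(C)C)(C(C)C)C(C)C | intermediate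
40 | tert-butyl bromoacetate | BrCC(=O)OC(C)(C)C | starting material
41 | sodium (Z)-enolate of 39 | COc1cc(C/C=C(\O[Na])N2C(=O)OC[C@@H]2Cc2ccccc2)ccc1O[Si](C(C)C)(C(C)C)C(C)C | intermediate (not isolated)
42 | tert-butyl (3R)-3-(Ar1-methyl)-4-[(4S)-4-benzyl-2-oxo-1,3-oxazolidin-3-yl]-4-oxobutanoate | COc1cc(C[C@H](CC(=O)OC(C)(C)C)C(=O)N2C(=O)OC[C@@H]2Cc2ccccc2)ccc1O[Si](C(C)C)(C(C)C)C(C)C | intermediate
43 | tert-butyl (3R)-3-(Ar1-methyl)-4-hydroxybutanoate | COc1cc(C[C@H](CC(=O)OC(C)(C)C)CO)ccc1O[Si](C(C)C)(C(C)C)C(C)C | intermediate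
44 | tert-butyl (3R)-3-(Ar1-methyl)-4-(pivaloyloxy)butanoate | COc1cc(C[C@H](CC(=O)OC(C)(C)C)COC(=O)C(C)(C)C)ccc1O[Si](C(C)C)(C(C)C)C(C)C | intermediate
45 | (4R)-4-benzyl-1,3-oxazolidin-2-one | O=C1OC[C@@H](Cc2ccccc2)N1 | starting material
46 | (3R)-3-(Ar1-methyl)-4-(pivaloyloxy)butanoic acid | COc1cc(C[C@H](CC(=O)O)COC(=O)C(C)(C)C)ccc1O[Si](C(C)C)(C(C)C)C(C)C | intermediate (not isolated)
47 | mixed pivalic anhydride of 46 | COc1cc(C[C@H](CC(=O)OC(=O)C(C)(C)C)COC(=O)C(C)(C)C)ccc1O[Si](C(C)C)(C(C)C)C(C)C | intermediate (not isolated)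
48 | (2R)-2-(Ar1-methyl)-4-[(4R)-4-benzyl-2-oxo-1,3-oxazolidin-3-yl]-4-oxobutyl pivalate | COc1cc(C[C@H](CC(=O)N2C(=O)OC[C@H]2Cc2ccccc2)COC(=O)C(C)(C)C)ccc1O[Si](C(C)C)(C(C)C)C(C)C | intermediate
49 | trimethylsilyl ether of 50 (at the benzylic oxygen) | COc1cc(C[C@@H](COC(=O)C(C)(C)C)[C@H](C(=O)N2C(=O)OC[C@H]2Cc2ccccc2)[C@@H](O[Si](C)(C)C)c3cc(OC)c4c(c3)[C@@H](CO[Si](C)(C)C(C)(C)C)[C@H](c3cc(OC)c5c(c3)[C@H](CO[Si](C)(C)C(C)(C)C)[C@@H](c3ccc(O[Si](C(C)C)(C(C)C)C(C)C)c(OC)c3)O5)O4)ccc1O[Si](C(C)C)(C(C)C)C(C)C | intermediate (not isolated)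
50 | (2R,3S,4R)-2-(Ar1-methyl)-3-{[(4R)-4-benzyl-2-oxo-1,3-oxazolidin-3-yl]carbonyl}-4-DB2-4-hydroxybutyl pivalate (anti-aldol adduct) | COc1cc(C[C@@H](COC(=O)C(C)(C)C)[C@H](C(=O)N2C(=O)OC[C@H]2Cc2ccccc2)[C@@H](O)c3cc(OC)c4c(c3)[C@@H](CO[Si](C)(C)C(C)(C)C)[C@H](c3cc(OC)c5c(c3)[C@H](CO[Si](C)(C)C(C)(C)C)[C@@H](c3ccc(O[Si](C(C)C)(C(C)C)C(C)C)c(OC)c3)O5)O4)ccc1O[Si](C(C)C)(C(C)C)C(C)C | intermediate
51 | (2R,3R,4R)-2-(Ar1-methyl)-4-DB2-4-hydroxy-3-(hydroxymethyl)butyl pivalate | COc1cc(C[C@@H](COC(=O)C(C)(C)C)[C@H](CO)[C@@H](O)c3cc(OC)c4c(c3)[C@@H](CO[Si](C)(C)C(C)(C)C)[C@H](c3cc(OC)c5c(c3)[C@H](CO[Si](C)(C)C(C)(C)C)[C@@H](c3ccc(O[Si](C(C)C)(C(C)C)C(C)C)c(OC)c3)O5)O4)ccc1O[Si](C(C)C)(C(C)C)C(C)C | intermediate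
52 | (2R,3R,4R)-2-(Ar1-methyl)-3-(TBDPS-oxymethyl)-4-DB2-4-hydroxybutyl pivalate | COc1cc(C[C@@H](COC(=O)C(C)(C)C)[C@H](CO[Si](c6ccccc6)(c6ccccc6)C(C)(C)C)[C@@H](O)c3cc(OC)c4c(c3)[C@@H](CO[Si](C)(C)C(C)(C)C)[C@H](c3cc(OC)c5c(c3)[C@H](CO[Si](C)(C)C(C)(C)C)[C@@H](c3ccc(O[Si](C(C)C)(C(C)C)C(C)C)c(OC)c3)O5)O4)ccc1O[Si](C(C)C)(C(C)C)C(C)C | intermediate
53 | (1R,2R,3R)-3-(Ar1-methyl)-2-(TBDPS-oxymethyl)-1-DB2-butane-1,4-diol | COc1cc(C[C@@H](CO)[C@H](CO[Si](c6ccccc6)(c6ccccc6)C(C)(C)C)[C@@H](O)c3cc(OC)c4c(c3)[C@@H](CO[Si](C)(C)C(C)(C)C)[C@H](c3cc(OC)c5c(c3)[C@H](CO[Si](C)(C)C(C)(C)C)[C@@H](c3ccc(O[Si](C(C)C)(C(C)C)C(C)C)c(OC)c3)O5)O4)ccc1O[Si](C(C)C)(C(C)C)C(C)C | intermediate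
54 | (2R,3R,4R)-2-(Ar1-methyl)-3-(TBDPS-oxymethyl)-4-DB2-4-hydroxybutyl 4-methylbenzenesulfonate | COc1cc(C[C@@H](COS(=O)(=O)c6ccc(C)cc6)[C@H](CO[Si](c6ccccc6)(c6ccccc6)C(C)(C)C)[C@@H](O)c3cc(OC)c4c(c3)[C@@H](CO[Si](C)(C)C(C)(C)C)[C@H](c3cc(OC)c5c(c3)[C@H](CO[Si](C)(C)C(C)(C)C)[C@@H](c3ccc(O[Si](C(C)C)(C(C)C)C(C)C)c(OC)c3)O5)O4)ccc1O[Si](C(C)C)(C(C)C)C(C)C | intermediate (not isolated)
55 | (2R,3R,4R)-4-(Ar1-methyl)-3-(TBDPS-oxymethyl)-2-DB2-oxolane (all-cis) | COc1cc(C[C@H]2CO[C@@H](c3cc(OC)c4c(c3)[C@@H](CO[Si](C)(C)C(C)(C)C)[C@H](c3cc(OC)c5c(c3)[C@H](CO[Si](C)(C)C(C)(C)C)[C@@H](c3ccc(O[Si](C(C)C)(C(C)C)C(C)C)c(OC)c3)O5)O4)[C@H]2CO[Si](c6ccccc6)(c6ccccc6)C(C)(C)C)ccc1O[Si](C(C)C)(C(C)C)C(C)C | intermediate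
56 | CNP0395728.1: 4-{[(3R,4R,5R)-5-{(2R,3S)-3-(hydroxymethyl)-2-[(2S,3R)-2-(4-hydroxy-3-methoxyphenyl)-3-(hydroxymethyl)-7-methoxy-2,3-dihydro-1-benzofuran-5-yl]-7-methoxy-2,3-dihydro-1-benzofuran-5-yl}-4-(hydroxymethyl)oxolan-3-yl]methyl}-2-methoxyphenol | COc1cc(C[C@H]2CO[C@@H](c3cc(OC)c4c(c3)[C@@H](CO)[C@H](c3cc(OC)c5c(c3)[C@H](CO)[C@@H](c3ccc(O)c(OC)c3)O5)O4)[C@H]2CO)ccc1O | target

**Step count and risks**

Total step count: 28. Longest linear sequence: 20 steps (steps 1, 2, 5–16 and 23–28, starting from 1).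

Steps most likely to fail:

Step 12 (the same hazard exists in step 6). The lithium enolate of the flavanone may open by retro-oxa-Michael expulsion of the phenoxide before it is acylated, which would scramble C2 on re-closure or divert material to the chalcone. The fallback sets out from 23 and introduces the diazo group without any enolate. Acid-promoted α-nitrosation (isoamyl nitrite, Me3SiCl, CH2Cl2, −20 °C) should give the 3-hydroxyimino ketone F1. The Forster reaction of this oxime with chloramine (NaOCl, aqueous NH3, NaOH, 0 °C) should then give the diazo ketone, so the route is rejoined at 26.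

Step 23. Addition of the magnesium enolate to the electron-rich aldehyde may be slow, so that retro-aldol equilibration and O-silylation of the enolate compete, or the enolate face may be discriminated poorly next to the β-stereocentre. The fallback sets out from acid 46. Coupling with (4S)-4-benzyl-1,3-thiazolidine-2-thione (EDC·HCl, DMAP, CH2Cl2) would give the N-acylthiazolidinethione F2, whose more acidic α-hydrogens allow MgBr2·OEt2-catalysed anti-aldol addition to 33 (Et3N, Me3SiCl, EtOAc). This variant is expected to run through a non-chelated enolate with the complementary facial sense, so the (4S)-thione should give the same anti adduct, first as the trimethylsilyl ether F3 and, after mild acid work-up, as the hydroxy thioimide F4. Reduction with NaBH4 (THF–EtOH, 0 °C) would cleave the auxiliary, and the route is rejoined at 51.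

Step 27. Sulfonylation or ionisation at the electron-rich benzylic hydroxyl may compete with activation of the primary one, opening an SN1 closure that epimerises C2 towards the less crowded 2,3-trans ring; closure of the crowded all-cis ring may also be slow. The fallback sets out from 53 and makes the O1–C5 bond at the carbonyl oxidation level, where the benzylic C–O bond is never activated. Oxidation of the primary alcohol (TEMPO, PhI(OAc)2, CH2Cl2) should proceed through the lactol to the γ-lactone F5. Reduction with i-Bu2AlH at −78 °C would give the lactol F6, and removal of the anomeric hydroxyl with Et3SiH and BF3·OEt2 at −78 °C (oxocarbenium ion at C5, no stereocentre involved) would give the oxolane, so the route is rejoined at 55.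

Further compounds
F1 | step 12 | (2S)-6-bromo-3-(hydroxyimino)-8-methoxy-2-DB1-chroman-4-one (C2 spatially as in 23; oxime geometry undefined) | Brc1cc(OC)c2c(c1)C(=O)C(=NO)[C@H](c1cc(OC)c3c(c1)[C@H](CO[Si](C)(C)C(C)(C)C)[C@@H](c1ccc(O[Si](C(C)C)(C(C)C)C(C)C)c(OC)c1)O3)O2
F2 | step 23 | (2R)-2-(Ar1-methyl)-4-[(4S)-4-benzyl-2-thioxo-1,3-thiazolidin-3-yl]-4-oxobutyl pivalate | COc1cc(C[C@H](CC(=O)N2C(=S)SC[C@@H]2Cc2ccccc2)COC(=O)C(C)(C)C)ccc1O[Si](C(C)C)(C(C)C)C(C)C
F3 | step 23 | trimethylsilyl ether of F4 (at the benzylic oxygen) | COc1cc(C[C@@H](COC(=O)C(C)(C)C)[C@H](C(=O)N2C(=S)SC[C@@H]2Cc2ccccc2)[C@@H](O[Si](C)(C)C)c3cc(OC)c4c(c3)[C@@H](CO[Si](C)(C)C(C)(C)C)[C@H](c3cc(OC)c5c(c3)[C@H](CO[Si](C)(C)C(C)(C)C)[C@@H](c3ccc(O[Si](C(C)C)(C(C)C)C(C)C)c(OC)c3)O5)O4)ccc1O[Si](C(C)C)(C(C)C)C(C)C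
F4 | step 23 | (2R,3S,4R)-2-(Ar1-methyl)-3-{[(4S)-4-benzyl-2-thioxo-1,3-thiazolidin-3-yl]carbonyl}-4-DB2-4-hydroxybutyl pivalate | COc1cc(C[C@@H](COC(=O)C(C)(C)C)[C@H](C(=O)N2C(=S)SC[C@@H]2Cc2ccccc2)[C@@H](O)c3cc(OC)c4c(c3)[C@@H](CO[Si](C)(C)C(C)(C)C)[C@H](c3cc(OC)c5c(c3)[C@H](CO[Si](C)(C)C(C)(C)C)[C@@H](c3ccc(O[Si](C(C)C)(C(C)C)C(C)C)c(OC)c3)O5)O4)ccc1O[Si](C(C)C)(C(C)C)C(C)C
F5 | step 27 | (3R,4R,5R)-3-(Ar1-methyl)-4-(TBDPS-oxymethyl)-5-DB2-oxolan-2-one | COc1cc(C[C@H]2C(=O)O[C@@H](c3cc(OC)c4c(c3)[C@@H](CO[Si](C)(C)C(C)(C)C)[C@H](c3cc(OC)c5c(c3)[C@H](CO[Si](C)(C)C(C)(C)C)[C@@H](c3ccc(O[Si](C(C)C)(C(C)C)C(C)C)c(OC)c3)O5)O4)[C@H]2CO[Si](c6ccccc6)(c6ccccc6)C(C)(C)C)ccc1O[Si](C(C)C)(C(C)C)C(C)C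
F6 | step 27 | (3R,4R,5R)-3-(Ar1-methyl)-4-(TBDPS-oxymethyl)-5-DB2-oxolan-2-ol (anomeric mixture) | COc1cc(C[C@H]2C(O)O[C@@H](c3cc(OC)c4c(c3)[C@@H](CO[Si](C)(C)C(C)(C)C)[C@H](c3cc(OC)c5c(c3)[C@H](CO[Si](C)(C)C(C)(C)C)[C@@H](c3ccc(O[Si](C(C)C)(C(C)C)C(C)C)c(OC)c3)O5)O4)[C@H]2CO[Si](c6ccccc6)(c6ccccc6)C(C)(C)C)ccc1O[Si](C(C)C)(C(C)C)C(C)C
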